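**Retrosynthetic overview**
1. Target 26 ← desilylation, C8 methylenation, O3 acetylation and C9 alkylation with the C11–C16 iodide 21 ← trans-decalin enone 16 (C8=O, C6=C7, free 3α-OH).
2. 16 ← β-elimination of O3 from C6 and epimerisation of C5 ← bridged tricyclic vinylogous ester 13, in which the axial 3α-oxygen of ring A is bonded to C6 of ring B.
3. 13 ← key step from monocyclic ketal 10. Feature used: O3 and C6 are 1,4-related across C4–C5, so O3–C3–C4–C5=C6(–C7H3) can be a 2-methyl-4,5-dihydrofuran whose C5 and then C7 are nucleophilic (a tethered acetone α,α'-dianion), while C10=C9(C8) is an alkylidene Meldrum's acid, electrophilic at C10 and at C8.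
4. 10 ← Knoevenagel condensation, ozonolysis and alkynol cycloketalisation ← acyclic hydroxy ester 6; C3 and C4 come from a Noyori hydrogenation and two Fráter–Seebach alkylations of an acetoacetate.
5. Ring order: temporary O3–C6 oxolane (step 5), ring A (C5–C10) then ring B (C7–C8) in step 8, oxolane opened in step 10.

Key step: step 8

Assumption: 2-(trimethylsilyl)ethyl 3-oxobutanoate (1) and tert-butyl(but-3-yn-1-yloxy)dimethylsilane (17) are taken as catalogue compounds; atom numbers in the text are those of the labdane skeleton of the target.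

**Route**

Step 1
Reactants: 1 2-(trimethylsilyl)ethyl 3-oxobutanoate; 2 3-bromo-2-methylprop-1-ene
Product: 3 2-(trimethylsilyl)ethyl 6-methyl-3-oxohept-6-enoate
Conditions: NaH, then n-BuLi, THF, 0 °C; then 2, 0 → 23 °C; aq NH4Cl
Reagents that add atoms: none
Why: Acetoacetate dianion alkylation, in which the more nucleophilic γ-carbon displaces the allylic bromide and forms the C1–C2 bond while C4 stays free.

Step 2
Reactants: 3 2-(trimethylsilyl)ethyl 6-methyl-3-oxohept-6-enoate
Product: 4 2-(trimethylsilyl)ethyl (3R)-3-hydroxy-6-methylhept-6-enoate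
Conditions: H2 (10 atm), RuCl2[(R)-BINAP] (0.5 mol %), EtOH, 50 °C
Reagents that add atoms: none
Why: Noyori asymmetric hydrogenation of a β-keto ester, in which the (R)-BINAP–Ru chelate should deliver hydride to one carbonyl face and set C3 as R, the isolated 1,1-disubstituted alkene being inert.

Step 3
Reactants: 4 2-(trimethylsilyl)ethyl (3R)-3-hydroxy-6-methylhept-6-enoate
Product: 5 2-(trimethylsilyl)ethyl (2R,3R)-3-hydroxy-2,6-dimethylhept-6-enoate
Conditions: LDA (2.2 equiv), THF, −78 → −20 °C; MeI, DMPU, −78 → −20 °C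
Reagents that add atoms: iodomethane, CI
Why: Fráter–Seebach alkylation, in which the chelated alkoxide–enolate dianion is methylated on the face opposite the C3 side chain to give the 2,3-anti ester.

Step 4
Reactants: 5 2-(trimethylsilyl)ethyl (2R,3R)-3-hydroxy-2,6-dimethylhept-6-enoate
Product: 6 2-(trimethylsilyl)ethyl (2R,3R)-3-hydroxy-2,6-dimethyl-2-(prop-2-yn-1-yl)hept-6-enoate
Conditions: LDA (2.2 equiv), THF, −78 → −20 °C; HC≡CCH2Br, DMPU, −78 → 0 °C
Reagents that add atoms: 3-bromoprop-1-yne, C#CCBr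
Why: Second Fráter–Seebach alkylation, in which the propargyl group (C5–C7) again enters opposite the C3 side chain, so the quaternary C4 should receive the R configuration of the target.

Step 5
Reactants: 6 2-(trimethylsilyl)ethyl (2R,3R)-3-hydroxy-2,6-dimethyl-2-(prop-2-yn-1-yl)hept-6-enoate
Product: 7 2-(trimethylsilyl)ethyl (2R,3R)-5-methoxy-3,5-dimethyl-2-(3-methylbut-3-en-1-yl)oxolane-3-carboxylate (both anomers at the ketal carbon)
Conditions: Ph3PAuCl (2 mol %), AgOTf (2 mol %), MeOH, 23 °C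
Reagents that add atoms: methanol, CO
Why: Gold-catalysed 5-exo-dig hydroalkoxylation of the 4-pentyn-1-ol unit followed by Markovnikov addition of methanol (alkynol cycloketalisation) ties O3 to C6 as a mixed ketal.

Step 6
Reactants: 7 2-(trimethylsilyl)ethyl (2R,3R)-5-methoxy-3,5-dimethyl-2-(3-methylbut-3-en-1-yl)oxolane-3-carboxylate
Product: 8 2-(trimethylsilyl)ethyl (2R,3R)-5-methoxy-3,5-dimethyl-2-(3-oxobutyl)oxolane-3-carboxylate
Conditions: O3, NaHCO3, CH2Cl2/MeOH, −78 °C; Me2S, −78 → 23 °C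
Reagents that add atoms: ozone, [O-][O+]=O
Why: Ozonolysis with reductive work-up cleaves the only C=C bond to the C10 methyl ketone, the buffered ketal and the esters being inert.

Step 7
Reactants: 8 2-(trimethylsilyl)ethyl (2R,3R)-5-methoxy-3,5-dimethyl-2-(3-oxobutyl)oxolane-3-carboxylate; 9 2,2-dimethyl-1,3-dioxane-4,6-dione (Meldrum's acid)
Product: 10 2-(trimethylsilyl)ethyl (2R,3R)-2-[3-(2,2-dimethyl-4,6-dioxo-1,3-dioxan-5-ylidene)butyl]-5-methoxy-3,5-dimethyloxolane-3-carboxylate
Conditions: TiCl4, pyridine, THF, 0 → 23 °C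
Reagents that add atoms: none
Why: TiCl4/pyridine-mediated Knoevenagel condensation, the usual way to make tetrasubstituted alkylidene Meldrum's acids from methyl ketones, with excess pyridine buffering the ketal.

Step 8
Reactants: 10 2-(trimethylsilyl)ethyl (2R,3R)-2-[3-(2,2-dimethyl-4,6-dioxo-1,3-dioxan-5-ylidene)butyl]-5-methoxy-3,5-dimethyloxolane-3-carboxylate
Product: 13 bridged tricyclic vinylogous ester (rings A and B cis-fused; O3 bonded to C6; C6=C7–C8=O; C9 methylene), via dihydrofuran enol ether 11 (not isolated), via bridged Meldrum's acid adduct 12 (not isolated)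
Conditions: Sc(OTf)3 (15 mol %), 4 Å MS, MeNO2, 23 °C, then 100 °C
Reagents that add atoms: none
Why: Proposed new method: Sc(OTf)3 should ionise the methyl ketal to an oxocarbenium ion that loses H5 to give enol ether 11, whose C5 adds to C10 of the activated alkylidene Meldrum's acid (6-exo-trig closure of ring A as a 6-oxabicyclo[3.2.1]octane); the new C6 oxocarbenium ion can deprotonate only at C7, because C5 is now a bridgehead, giving the exocyclic enol ether 12, and C7 then attacks the Meldrum's acid carbonyl C8 (6-exo-trig acyl substitution closing ring B) with loss of acetone and CO2 to leave vinylogous ester 13. The closest known reaction types are the Sc(OTf)3-catalysed domino conjugate addition/Friedel–Crafts acylation of alkylidene Meldrum's acids with electron-rich arenes and the hetero-Diels–Alder and Michael reactions of alkylidene Meldrum's acids with enol ethers; here a tethered 2-methyl-4,5-dihydrofuran acts as the π-nucleophile twice. C5 is set by the two-carbon tether from C3, which allows attack only on the enol ether face syn to the tether (this gives 5β-H, corrected in step 10), and C10 is set by a chair-like transition state in which the small methyl group, not the Meldrum's acid-bearing C9, is axial beside the axial C4 ester. The step needs regioselectivity (C5 before C7, then C7 only) and diastereoselectivity at C10: ring size (six against eight or ten) secures the first bond, the bridgehead position of C5 secures the second, and only the C10 epimer with C9 equatorial can reach C8 while the conjugate addition stays reversible.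

Step 9
Reactants: 13 bridged tricyclic vinylogous ester
Product: 14 bridged tricyclic β-alkoxy ketone (C6–H, C7 methylene, C8=O, O3–C6 ether intact)
Conditions: H2 (1 atm), Pd/C, EtOAc, 23 °C
Reagents that add atoms: none
Why: Heterogeneous hydrogenation of the β-alkoxy enone C6=C7, as known for dihydropyranones, should add hydrogen from the exposed face, with no other reducible group present.

Step 10
Reactants: 14 bridged tricyclic β-alkoxy ketone
Product: 16 2-(trimethylsilyl)ethyl 3α-hydroxy-8-oxo-11,12,13,14,15,16,17-heptanorlabd-6-en-19-oate (trans-decalin, 5α-H), via cis-fused enone 15 (not isolated)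
Conditions: KOtBu (0.3 equiv), t-BuOH/THF, 23 °C
Reagents that add atoms: none
Why: Base-induced retro-oxa-Michael (E1cB) elimination of O3 from C6 opens the ether bridge to cis-enone 15, whose C5–H is γ to the carbonyl and should epimerise through the dienolate to the trans-decalin 16, which cannot re-close because the axial 3α-OH no longer reaches C6.

Step 11
Reactants: 17 tert-butyl(but-3-yn-1-yloxy)dimethylsilane
Product: 18 (2E)-5-{[tert-butyl(dimethyl)silyl]oxy}-3-methylpent-2-en-1-ol
Conditions: Me3Al, Cp2ZrCl2 (25 mol %), CH2Cl2, 0 → 23 °C; then n-BuLi, (CH2O)n, THF, −78 → 23 °C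
Reagents that add atoms: trimethylaluminium, C[Al](C)C; formaldehyde (as paraformaldehyde), C=O
Why: Negishi zirconium-catalysed carboalumination adds methyl and aluminium syn across the alkyne and hydroxymethylation of the alkenylalanate proceeds with retention, fixing the 13E geometry.

Step 12
Reactants: 18 (2E)-5-{[tert-butyl(dimethyl)silyl]oxy}-3-methylpent-2-en-1-ol
Product: 19 tert-butyl{[(2E)-5-{[tert-butyl(dimethyl)silyl]oxy}-3-methylpent-2-en-1-yl]oxy}diphenylsilane
Conditions: TBDPSCl, imidazole, DMF, 23 °C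
Reagents that add atoms: tert-butyl(chloro)diphenylsilane, CC(C)(C)[Si](Cl)(c1ccccc1)c1ccccc1
Why: Standard silylation of the primary allylic alcohol (O15).

Step 13
Reactants: 19 tert-butyl{[(2E)-5-{[tert-butyl(dimethyl)silyl]oxy}-3-methylpent-2-en-1-yl]oxy}diphenylsilane
Product: 20 (3E)-5-{[tert-butyl(diphenyl)silyl]oxy}-3-methylpent-3-en-1-ol
Conditions: PPTS (10 mol %), EtOH, 45 °C
Reagents that add atoms: none
Why: Acid-catalysed ethanolysis removes the primary TBS ether much faster than the bulkier, more acid-stable TBDPS ether.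

Step 14
Reactants: 20 (3E)-5-{[tert-butyl(diphenyl)silyl]oxy}-3-methylpent-3-en-1-ol
Product: 21 tert-butyl{[(2E)-5-iodo-3-methylpent-2-en-1-yl]oxy}diphenylsilane
Conditions: I2, PPh3, imidazole, CH2Cl2, 0 → 23 °C
Reagents that add atoms: iodine, II
Why: Appel-type iodination converts the primary alcohol into the iodide without touching the E-alkene.

Step 15
Reactants: 16 2-(trimethylsilyl)ethyl 3α-hydroxy-8-oxo-11,12,13,14,15,16,17-heptanorlabd-6-en-19-oate; 21 tert-butyl{[(2E)-5-iodo-3-methylpent-2-en-1-yl]oxy}diphenylsilane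
Product: 22 2-(trimethylsilyl)ethyl 15-{[tert-butyl(diphenyl)silyl]oxy}-3α-hydroxy-8-oxo-17-norlabda-6,13E-dien-19-oate (C9 epimers)
Conditions: LDA (2.3 equiv), THF/DMPU, −78 °C; then 21, −78 → −20 °C
Reagents that add atoms: none
Why: After the O3 alkoxide forms, kinetic deprotonation of the cross-conjugated enone occurs at the α' carbon C9 and SN2 enolate alkylation with the primary iodide installs C11–C16, the C9 configuration being equilibrated in step 16.

Step 16
Reactants: 22 2-(trimethylsilyl)ethyl 15-{[tert-butyl(diphenyl)silyl]oxy}-3α-hydroxy-8-oxo-17-norlabda-6,13E-dien-19-oate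
Product: 23 2-(trimethylsilyl)ethyl 15-{[tert-butyl(diphenyl)silyl]oxy}-3α-hydroxy-8-oxo-17-norlabd-13E-en-19-oate (9α-H)
Conditions: L-Selectride (2.2 equiv), THF, −78 °C; aq NH4Cl; then K2CO3, MeOH, 23 °C
Reagents that add atoms: none
Why: L-Selectride conjugate reduction of the β-unsubstituted cyclohexenone (hydride to C6, the carbonyl being shielded by C9 and C10) followed by base equilibration of C9 to the equatorial side chain next to the C8 ketone.

Step 17
Reactants: 23 2-(trimethylsilyl)ethyl 15-{[tert-butyl(diphenyl)silyl]oxy}-3α-hydroxy-8-oxo-17-norlabd-13E-en-19-oate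
Product: 24 2-(trimethylsilyl)ethyl 3α-acetoxy-15-{[tert-butyl(diphenyl)silyl]oxy}-8-oxo-17-norlabd-13E-en-19-oate
Conditions: Ac2O, DMAP, pyridine, 40 °C
Reagents that add atoms: acetic anhydride, CC(=O)OC(C)=O
Why: DMAP-catalysed acylation of the hindered axial 3α-alcohol, with the ketone, esters and silyl ether unaffected.

Step 18
Reactants: 24 2-(trimethylsilyl)ethyl 3α-acetoxy-15-{[tert-butyl(diphenyl)silyl]oxy}-8-oxo-17-norlabd-13E-en-19-oate
Product: 25 2-(trimethylsilyl)ethyl 3α-acetoxy-15-{[tert-butyl(diphenyl)silyl]oxy}labda-8(17),13E-dien-19-oate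
Conditions: Zn, CH2Br2, TiCl4, THF/CH2Cl2, 0 → 23 °C
Reagents that add atoms: dibromomethane, BrCBr
Why: Lombardo methylenation is non-basic and ketone-selective, so the epimerisable C9 centre, the acetate and the esters should survive while C17 is introduced.

Step 19
Reactants: 25 2-(trimethylsilyl)ethyl 3α-acetoxy-15-{[tert-butyl(diphenyl)silyl]oxy}labda-8(17),13E-dien-19-oate
Product: 26 3α-acetoxy-15-hydroxylabda-8(17),13E-dien-19-oic acid (CNP0395853.1)
Conditions: TBAF, THF, 0 → 23 °C; then dilute HCl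
Reagents that add atoms: none
Why: Fluoride cleaves the 2-(trimethylsilyl)ethyl ester by β-elimination and the TBDPS ether by attack at silicon in one operation, leaving the hindered secondary acetate.

**Compound list**
1 | 2-(trimethylsilyl)ethyl 3-oxobutanoate | CC(=O)CC(=O)OCC[Si](C)(C)C | starting material
2 | 3-bromo-2-methylprop-1-ene | C=C(C)CBr | starting material
3 | 2-(trimethylsilyl)ethyl 6-methyl-3-oxohept-6-enoate | C=C(C)CCC(=O)CC(=O)OCC[Si](C)(C)C | intermediate
4 | 2-(trimethylsilyl)ethyl (3R)-3-hydroxy-6-methylhept-6-enoate | C=C(C)CC[C@@H](O)CC(=O)OCC[Si](C)(C)C | intermediate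
5 | 2-(trimethylsilyl)ethyl (2R,3R)-3-hydroxy-2,6-dimethylhept-6-enoate | C=C(C)CC[C@@H](O)[C@@H](C)C(=O)OCC[Si](C)(C)C | intermediate
6 | 2-(trimethylsilyl)ethyl (2R,3R)-3-hydroxy-2,6-dimethyl-2-(prop-2-yn-1-yl)hept-6-enoate | C=C(C)CC[C@@H](O)[C@@](C)(CC#C)C(=O)OCC[Si](C)(C)C | intermediate
7 | 2-(trimethylsilyl)ethyl (2R,3R)-5-methoxy-3,5-dimethyl-2-(3-methylbut-3-en-1-yl)oxolane-3-carboxylate (ketal anomers) | C=C(C)CC[C@H]1OC(C)(OC)C[C@@]1(C)C(=O)OCC[Si](C)(C)C | intermediate
8 | 2-(trimethylsilyl)ethyl (2R,3R)-5-methoxy-3,5-dimethyl-2-(3-oxobutyl)oxolane-3-carboxylate | CC(=O)CC[C@H]1OC(C)(OC)C[C@@]1(C)C(=O)OCC[Si](C)(C)C | intermediate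
9 | 2,2-dimethyl-1,3-dioxane-4,6-dione (Meldrum's acid) | CC1(C)OC(=O)CC(=O)O1 | starting material
10 | 2-(trimethylsilyl)ethyl (2R,3R)-2-[3-(2,2-dimethyl-4,6-dioxo-1,3-dioxan-5-ylidene)butyl]-5-methoxy-3,5-dimethyloxolane-3-carboxylate | CC(CC[C@H]1OC(C)(OC)C[C@@]1(C)C(=O)OCC[Si](C)(C)C)=C2C(=O)OC(C)(C)OC2=O | intermediate
11 | 2-(trimethylsilyl)ethyl (2R,3R)-2-[3-(2,2-dimethyl-4,6-dioxo-1,3-dioxan-5-ylidene)butyl]-3,5-dimethyl-2,3-dihydrofuran-3-carboxylate (enol ether C5=C6) | CC(CC[C@H]1OC(C)=C[C@@]1(C)C(=O)OCC[Si](C)(C)C)=C2C(=O)OC(C)(C)OC2=O | intermediate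
12 | 6-oxabicyclo[3.2.1]octane adduct: ring A closed (C5–C10), O3–C6 bridge, exocyclic C6=C7H2 enol ether, C10 bearing axial methyl and the Meldrum's acid ring through C9 | C=C1O[C@@H]2CC[C@](C)(C3C(=O)OC(C)(C)OC3=O)[C@H]1[C@@]2(C)C(=O)OCC[Si](C)(C)C | intermediate
13 | bridged tricyclic vinylogous ester: 2-(trimethylsilyl)ethyl 3α,6-epoxy-8-oxo-11,12,13,14,15,16,17-heptanor-5β-labd-6-en-19-oate | O=C1C[C@@]2(C)CC[C@H]3OC(=C1)[C@@H]2[C@@]3(C)C(=O)OCC[Si](C)(C)C | intermediate
14 | bridged tricyclic β-alkoxy ketone: 2-(trimethylsilyl)ethyl 3α,6-epoxy-8-oxo-11,12,13,14,15,16,17-heptanor-5β-labdan-19-oate | O=C1C[C@@]2(C)CC[C@H]3O[C@@H](C1)[C@@H]2[C@@]3(C)C(=O)OCC[Si](C)(C)C | intermediate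
15 | 2-(trimethylsilyl)ethyl 3α-hydroxy-8-oxo-11,12,13,14,15,16,17-heptanor-5β-labd-6-en-19-oate (cis-fused enone) | O=C1C=C[C@H]2[C@](C)(CC[C@@H](O)[C@]2(C)C(=O)OCC[Si](C)(C)C)C1 | intermediate
16 | 2-(trimethylsilyl)ethyl 3α-hydroxy-8-oxo-11,12,13,14,15,16,17-heptanorlabd-6-en-19-oate (trans-fused enone) | O=C1C=C[C@@H]2[C@](C)(CC[C@@H](O)[C@]2(C)C(=O)OCC[Si](C)(C)C)C1 | intermediate
17 | tert-butyl(but-3-yn-1-yloxy)dimethylsilane | C#CCCO[Si](C)(C)C(C)(C)C | starting material
18 | (2E)-5-{[tert-butyl(dimethyl)silyl]oxy}-3-methylpent-2-en-1-ol | CC(C)(C)[Si](C)(C)OCC/C(C)=C/CO | intermediate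
19 | tert-butyl{[(2E)-5-{[tert-butyl(dimethyl)silyl]oxy}-3-methylpent-2-en-1-yl]oxy}diphenylsilane | CC(C)(C)[Si](C)(C)OCC/C(C)=C/CO[Si](c1ccccc1)(c1ccccc1)C(C)(C)C | intermediate
20 | (3E)-5-{[tert-butyl(diphenyl)silyl]oxy}-3-methylpent-3-en-1-ol | OCC/C(C)=C/CO[Si](c1ccccc1)(c1ccccc1)C(C)(C)C | intermediate
21 | tert-butyl{[(2E)-5-iodo-3-methylpent-2-en-1-yl]oxy}diphenylsilane | ICC/C(C)=C/CO[Si](c1ccccc1)(c1ccccc1)C(C)(C)C | intermediate
22 | 2-(trimethylsilyl)ethyl 15-{[tert-butyl(diphenyl)silyl]oxy}-3α-hydroxy-8-oxo-17-norlabda-6,13E-dien-19-oate (C9 epimers) | O=C1C=C[C@@H]2[C@](C)(CC[C@@H](O)[C@]2(C)C(=O)OCC[Si](C)(C)C)C1CC/C(C)=C/CO[Si](c3ccccc3)(c3ccccc3)C(C)(C)C | intermediate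
23 | 2-(trimethylsilyl)ethyl 15-{[tert-butyl(diphenyl)silyl]oxy}-3α-hydroxy-8-oxo-17-norlabd-13E-en-19-oate | O=C1CC[C@@H]2[C@](C)(CC[C@@H](O)[C@]2(C)C(=O)OCC[Si](C)(C)C)[C@H]1CC/C(C)=C/CO[Si](c3ccccc3)(c3ccccc3)C(C)(C)C | intermediate
24 | 2-(trimethylsilyl)ethyl 3α-acetoxy-15-{[tert-butyl(diphenyl)silyl]oxy}-8-oxo-17-norlabd-13E-en-19-oate | O=C1CC[C@@H]2[C@](C)(CC[C@@H](OC(C)=O)[C@]2(C)C(=O)OCC[Si](C)(C)C)[C@H]1CC/C(C)=C/CO[Si](c3ccccc3)(c3ccccc3)C(C)(C)C | intermediate
25 | 2-(trimethylsilyl)ethyl 3α-acetoxy-15-{[tert-butyl(diphenyl)silyl]oxy}labda-8(17),13E-dien-19-oate | C=C1CC[C@@H]2[C@](C)(CC[C@@H](OC(C)=O)[C@]2(C)C(=O)OCC[Si](C)(C)C)[C@H]1CC/C(C)=C/CO[Si](c3ccccc3)(c3ccccc3)C(C)(C)C | intermediate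
26 | 3α-acetoxy-15-hydroxylabda-8(17),13E-dien-19-oic acid (CNP0395853.1) | C=C1CC[C@@H]2[C@](C)(CC[C@@H](OC(C)=O)[C@]2(C)C(=O)O)[C@H]1CC/C(C)=C/CO | target

**Count and risks**
Total step count: 19. Longest linear sequence: 15 (steps 1–10 and 15–19; steps 11–14 make the side-chain iodide).

Steps most likely to fail:

1. Step 8 (Proposed new method). The enol ether may be lost to hydrolysis or oligomerisation under the Lewis acid, or the sequence may stall after the conjugate addition because C-acylation by the Meldrum's acid carbonyl is too slow. Fallback with known chemistry, setting out from 8 and coming back at 13: Horner–Wadsworth–Emmons olefination of 8 with trimethyl phosphonoacetate (NaH, THF) should give the 3-methyl enoate F1 (E/Z mixture, both usable). PPTS in wet acetone should hydrolyse the methyl ketal to the γ-hydroxy methyl ketone F2. NaOMe in refluxing MeOH should then effect the dimedone-type sequence of intramolecular Michael addition (C5 enolate to C10) and Dieckmann condensation (C7 enolate to C8), giving the 3α-hydroxy-6,8-dione F3, whose C5 equilibrates. TsOH in toluene with removal of water should close O3 onto the C6 carbonyl, the only one it can reach and only in the C10 epimer needed, to give 13.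

2. Step 15. SN2 attack by the neopentyl-like C9 enolate carbon may be so slow that E2 elimination of the homoallylic iodide and proton transfer take over. Fallback by aldol condensation and conjugate reduction, setting out from 16 and 20 and coming back at 24: Dess–Martin oxidation of 20 should give the β,γ-unsaturated aldehyde F4, used at once. The lithium dienolate of 16 (LDA, 2.3 equiv, −78 °C) should add to F4 to give the aldol F5 (C9 and C11 epimers). Ac2O/DMAP/pyridine should acetylate both hydroxyls to the diacetate F6, and DBU should eliminate the β-acetoxy ketone to the 9(11)-alkylidene dienone F7, which already carries the 3α-acetate. Hydrogenation of both enone C=C bonds under H2 with catalytic [(Ph3P)CuH]6, followed by brief DBU equilibration at C9, should give 24.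

3. Step 10. Re-addition of the liberated 3-alkoxide to C6 (reversible oxa-Michael reaction) may outrun the C5 epimerisation, so that the mixture stays on the side of 14 and 15. Fallback by trapping the alcohol before the epimerisation, setting out from 14 and coming back at 16: KOtBu (1.1 equiv) in THF at −78 → 0 °C followed by TESCl should give the cis-fused enone triethylsilyl ether F8, which can no longer re-close. Catalytic DBU in MeCN should epimerise C5 through the dienolate to the trans-fused enone silyl ether F9. HF·pyridine in THF should then remove the silyl group to give 16.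

Further compounds
F1 | step 8 | 2-(trimethylsilyl)ethyl (2R,3R)-5-methoxy-2-(5-methoxy-3-methyl-5-oxopent-3-en-1-yl)-3,5-dimethyloxolane-3-carboxylate | COC(=O)C=C(C)CC[C@H]1OC(C)(OC)C[C@@]1(C)C(=O)OCC[Si](C)(C)C
F2 | step 8 | 1-methyl 8-[2-(trimethylsilyl)ethyl] (6R,7R)-6-hydroxy-3,7-dimethyl-7-(2-oxopropyl)oct-2-enedioate | COC(=O)C=C(C)CC[C@@H](O)[C@@](C)(CC(C)=O)C(=O)OCC[Si](C)(C)C
F3 | step 8 | 2-(trimethylsilyl)ethyl 3α-hydroxy-6,8-dioxo-11,12,13,14,15,16,17-heptanorlabdan-19-oate (C5 epimers) | O=C1C[C@@]2(C)CC[C@@H](O)[C@](C)(C(=O)OCC[Si](C)(C)C)C2C(=O)C1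
F4 | step 15 | (3E)-5-{[tert-butyl(diphenyl)silyl]oxy}-3-methylpent-3-enal | O=CC/C(C)=C/CO[Si](c1ccccc1)(c1ccccc1)C(C)(C)C
F5 | step 15 | 2-(trimethylsilyl)ethyl 15-{[tert-butyl(diphenyl)silyl]oxy}-3α,11-dihydroxy-8-oxo-17-norlabda-6,13E-dien-19-oate (C9 and C11 epimers) | O=C1C=C[C@@H]2[C@](C)(CC[C@@H](O)[C@]2(C)C(=O)OCC[Si](C)(C)C)C1C(O)C/C(C)=C/CO[Si](c3ccccc3)(c3ccccc3)C(C)(C)C
F6 | step 15 | 2-(trimethylsilyl)ethyl 3α,11-diacetoxy-15-{[tert-butyl(diphenyl)silyl]oxy}-8-oxo-17-norlabda-6,13E-dien-19-oate | O=C1C=C[C@@H]2[C@](C)(CC[C@@H](OC(C)=O)[C@]2(C)C(=O)OCC[Si](C)(C)C)C1C(OC(C)=O)C/C(C)=C/CO[Si](c3ccccc3)(c3ccccc3)C(C)(C)C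
F7 | step 15 | 2-(trimethylsilyl)ethyl 3α-acetoxy-15-{[tert-butyl(diphenyl)silyl]oxy}-8-oxo-17-norlabda-6,9(11),13E-trien-19-oate | O=C1C=C[C@@H]2[C@](C)(CC[C@@H](OC(C)=O)[C@]2(C)C(=O)OCC[Si](C)(C)C)C1=CC/C(C)=C/CO[Si](c3ccccc3)(c3ccccc3)C(C)(C)C
F8 | step 10 | 2-(trimethylsilyl)ethyl 8-oxo-3α-[(triethylsilyl)oxy]-11,12,13,14,15,16,17-heptanor-5β-labd-6-en-19-oate | O=C1C=C[C@H]2[C@](C)(CC[C@@H](O[Si](CC)(CC)CC)[C@]2(C)C(=O)OCC[Si](C)(C)C)C1
F9 | step 10 | 2-(trimethylsilyl)ethyl 8-oxo-3α-[(triethylsilyl)oxy]-11,12,13,14,15,16,17-heptanorlabd-6-en-19-oate | O=C1C=C[C@@H]2[C@](C)(CC[C@@H](O[Si](CC)(CC)CC)[C@]2(C)C(=O)OCC[Si](C)(C)C)C1
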